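The readings stem from a simulated flask from invented constants, and the scatter is random.

**The decision.** Whether the flask can stop at 4.0 h on 1.20 equiv of reagent in the second phase, or needs a richer charge, depends on how much substrate remains at that time.

| setting | maple | alder | flask |
|---|---|---|---|
| substrate | 20 mM | 20 mM | 20 mM |
| reagent in the second phase | 0.80 equiv | 1.8 equiv | 1.20 equiv |
| remark | run made earlier | run made earlier |  |
| time |  |  | 4.0 h |
| volume of the second phase over the first |  |  | 0.25 |

| run | time / h | product / % |
|---|---|---|
| maple | 0.333 | 6.8 |
| maple | 0.833 | 24.3 |
| maple | 1.50 | 43.0 |
| maple | 2.50 | 58.0 |
| alder | 0.200 | 7.7 |
| alder | 0.417 | 21.8 |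
| alder | 1.00 | 57.8 |
| alder | 2.50 | 96.4 |

(scatter of a reading: 1 percentage point)

- how much product there is at 4.0 h, in percent of the substrate charged
- the change that raises the amount of product at 4.0 h, in percent of the substrate charged most ("none" if none brings more than 2 percentage points) (alpha / theta / none)
- amount of product at 4.0 h, in percent of the substrate charged, after theta

- in the second phase: reagent in the second phase; everything else is in the first
- charges count per volume of the first phase; a concentration in a rate is the amount of a species over the volume of its own phase; every rate counts per litre of the first phase
- steps that have been proposed: reagent in the reaction phase <-> reagent in the second phase; substrate + reagent in the reaction phase -> product; reagent in the reaction phase <-> dormant form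
- the earlier runs hold the two phases in the same ratio of volumes as the flask asked about

**The clock.** A substrate molecule waits to meet reagent in the reaction phase. Its chance per hour is a rate constant times c(reagent in the reaction phase). While that concentration holds steady, substrate falls pseudo-first-order, and the logarithm of charged over remaining substrate climbs in a straight line. Between its middle readings, the maple run climbs at 0.425 /h. Scaling by the charge predicts 0.957 /h for the alder run, whose middle readings give 1.06 /h, so the proportion roughly holds there. For the flask, the same scaling gives 0.638 /h, the substrate clock. Maple's line reaches zero at 0.179 h, a start-up delay read from the readings.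

**My reckoning.** Over 4.0 h less maple's delay, the flask's clock leaves an estimated 8.73% of the substrate, so product reaches about 91.3%. Theta, a doubled charge of reagent in the second phase, scaled the same way, gives about 99.2%. The clock carries no transfer coefficient, so it puts no figure on alpha, the doubling of that coefficient.

**The forecast.** It gives 89%, lower than the 91.3% of this reckoning, names theta as best and gives 99% after it, since more reagent “speeds both regimes”.

**The result.** The flask gives 91.8%. Theta adds 8.2 percentage points and reaches >99.9%, while alpha adds 3.7 points, so theta is best. Reagent in the reaction phase stands at 2.61 mM at 2.00 h and 2.28 mM at 4.00 h. Run forward from the 28.8% of substrate at 2.00 h, the clock leaves 8.04% at 4.00 h, and the flask holds 8.20%.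

    reagent in the reaction phase ⇌ reagent in the second phase, rate k1*([reagent in the reaction phase] - [reagent in the second phase]/K1) per volume of the first phase (partition coefficient = 1.20, kL = 0.00425 /min)
    substrate + reagent in the reaction phase → product (k = 4.29 /M/min)
    reagent in the reaction phase ⇌ dormant form (K = 0.810, k = 0.0834 /min)

**Second flask.** For the same flask read at 1.0 h, the clock leaves 59.2% of the substrate. The computed neighbour holds 57.2% substrate and 42.8% product.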